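Cuts: ring A at C8–O (SN2 lactonisation), C11=C13 (decarboxylative methylenation) and C7–C11 (malonyl radical onto an enol ether); the C11′–aryl bond (Pd α-arylation of the ring D lactone); C4–CH3 with the ring D C–O bond (methylcerium addition/lactonisation); C5–C1 with C5–C6 (carbene onto an arene); C2–C3 (anti-aldol).
Enabling feature: the tetrasubstituted ring-fusion alkene C1=C5 shared by rings B and C, with oxygenated C4 on C5. C1 and C6–C10 are the six carbons of a 4-methoxy-2-methylphenyl ring (arene CH3 = C14 on C10, anisole carbon = C8), and C5 is the carbene carbon of a diazoketone whose carbonyl is C4.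
Forward order: aldol chain, diazoketone, ring C closed while the benzene ring is expanded to ring B in one operation, ring D, aryl bromide joined, ring A last, then protecting-group exchange.
Stereochemistry: C2/C3 from an auxiliary-controlled anti-aldol; C4 by addition anti to both; C10 by conjugate hydride delivery anti to the C2 silyl ether; C7 and C11′ by thermodynamic equilibration; C8 by hindered hydride then SN2 inversion; the side-chain centre by Ir-catalysed asymmetric hydrogenation.

Key step: step 6

Remark: locants are guaiane-type. C1–C5 = ring C (C2 oxygenated, C3 chain-bearing, C4 quaternary); C1, C5–C10 = ring B; C11–C13 = ring A; C11′–C13′ = ring D; C14 = CH3 on C10. The β face is the one that carries the C2 oxygen, the C3 chain, the C4 oxygen, C14 and C11 in the target; α is the opposite face.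
Assumption: the facial sense written for the auxiliary aldol (step 2) follows the usual chelate model; the antipodal auxiliary would be taken otherwise. The ligand for the iridium hydrogenation (step 11) is taken as the enantiomer that delivers the drawn configuration.

Step 1
Reactants: 1 (4R)-4-benzyl-1,3-oxazolidin-2-one; 2 methyl 5-chloro-5-oxopentanoate
Product: 3 methyl 5-[(4R)-4-benzyl-2-oxo-1,3-oxazolidin-3-yl]-5-oxopentanoate
Conditions: n-BuLi, THF, −78 °C; then 2, −78 → 0 °C
Reagents that add atoms: none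
Why: N-acylation of the lithiated oxazolidinone by the acid chloride (acyl substitution) puts the auxiliary on the five-carbon chain that becomes C4, C3 and C13′–C12′, the methyl ester being far less electrophilic at −78 °C.

Step 2
Reactants: 3 methyl 5-[(4R)-4-benzyl-2-oxo-1,3-oxazolidin-3-yl]-5-oxopentanoate; 4 4-methoxy-2-methylbenzaldehyde
Product: 6 methyl (4S)-5-[(4R)-4-benzyl-2-oxo-1,3-oxazolidin-3-yl]-4-[(R)-hydroxy(4-methoxy-2-methylphenyl)methyl]-5-oxopentanoate, via trimethylsilyl ether 5 (not isolated)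
Conditions: MgCl2 (0.2 equiv), Et3N, Me3SiCl, EtOAc, 23 °C; then MeOH, PPTS (cat.), 0 °C
Reagents that add atoms: none
Why: Evans-type magnesium-catalysed, silyl-trapped anti-aldol reaction in which the chelated (Z)-magnesium enolate should be attacked by the non-enolisable aldehyde on the face away from the benzyl group, setting the (4S) and (R)-carbinol centres (C3 and C2, anti in the chain and therefore cis on ring C).

Step 3
Reactants: 6 anti-aldol adduct
Product: 7 methyl (4S)-5-[(4R)-4-benzyl-2-oxo-1,3-oxazolidin-3-yl]-4-[(R)-(tert-butyldimethylsilyloxy)(4-methoxy-2-methylphenyl)methyl]-5-oxopentanoate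
Conditions: t-BuMe2SiOTf, 2,6-lutidine, CH2Cl2, −78 → 0 °C
Reagents that add atoms: tert-butyldimethylsilyl triflate, CC(C)(C)[Si](C)(C)OS(=O)(=O)C(F)(F)F
Why: Silyl ether formation with the silyl triflate and a hindered pyridine base masks the C2 oxygen against O–H insertion in step 6 and creates the bulky group that later directs C10, without touching a stereocentre.

Step 4
Reactants: 7 silyl-protected imide
Product: 8 (2S)-2-[(R)-(tert-butyldimethylsilyloxy)(4-methoxy-2-methylphenyl)methyl]-5-methoxy-5-oxopentanoic acid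
Conditions: LiOH, H2O2, THF/H2O, 0 °C; Na2SO3; 1 M HCl to pH 3
Reagents that add atoms: hydrogen peroxide (as lithium hydroperoxide), OO
Why: Hydroperoxide cleavage of the N-acyl oxazolidinone attacks the exocyclic imide carbonyl selectively even next to the branched centre, spares the methyl ester and silyl ether at 0 °C, and is too weakly basic to epimerise C3.

Step 5
Reactants: 8 carboxylic acid
Product: 10 methyl (4S)-4-[(R)-(tert-butyldimethylsilyloxy)(4-methoxy-2-methylphenyl)methyl]-6-diazo-5-oxohexanoate, via mixed carbonic anhydride 9 (not isolated)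
Conditions: i-BuOCOCl, N-methylmorpholine, THF, −20 °C; then CH2N2, Et2O, 0 °C
Reagents that add atoms: diazomethane, C=[N+]=[N-]
Why: Acylation of diazomethane by the mixed carbonic anhydride (first stage of the Arndt–Eistert sequence) gives the α-diazoketone without epimerising the α-centre.

Step 6
Reactants: 10 diazoketone
Product: 14 methyl 3-[(2S,3R)-3-(tert-butyldimethylsilyloxy)-6-methoxy-4-methyl-1-oxo-1,2,3,8-tetrahydroazulen-2-yl]propanoate (C4=O; C5=C1; C10=C9; C8=C7; C6H2), via norcaradiene 11 (not isolated), via cycloheptatriene 12 (not isolated), via cross-conjugated trienone 13 (not isolated)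
Conditions: Rh2(OAc)4 (1 mol%), CH2Cl2, 40 °C, slow addition of 10; then Et3N (0.5 equiv), 23 °C; then toluene, 110 °C
Reagents that add atoms: none
Why: Rh2(OAc)4 turns the diazoketone into an electrophilic carbenoid at C5 that adds to the ipso/ortho bond C1–C6 of the anisole ring (intramolecular Buchner reaction) to give norcaradiene 11, whose disrotatory 6π electrocyclic opening breaks the transient C1–C6 bond and gives cycloheptatriene 12. Ring C closes by 5-exo attack of the carbenoid carbon on the ipso carbon (new bond C5–C1), the cyclopropane closes through the second carbenoid bond (C5–C6) and is only a temporary ring, and ring B arises from it by ring expansion of the benzene nucleus, not by a closure of its own. Et3N then moves the doubly activated C5 proton to C10 (13) and heating relocates it to C6 by a suprafacial [1,5]-hydrogen shift, so that both C5 epimers and both C10 epimers should converge on the one linearly conjugated trienone 14 that carries the C1=C5 ring-fusion alkene. The closest known reaction type is the dirhodium-catalysed cyclisation of 1-diazo-4-arylbutan-2-ones to dihydroazulenones followed by amine-mediated conjugation of the ring-fusion double bond. No lasting stereocentre is created (C5, C1, C6 and C10 are transient and erased), and C2 and C3 should survive because C3–H is far less acidic than the vinylogous protons and the thermal stage is base-free. The step needs chemoselectivity for arene addition over C–H insertion or attack on the silyl ether (the ipso carbon is para to methoxy, and the nearest C–H bonds are α to an ester or would give a four-membered ring), regioselectivity for the unsubstituted ortho carbon (the other bears the methyl group that becomes C14), and a thermodynamic preference for 14 (endocyclic tetrasubstituted enone, linear conjugation, methyl on an sp2 carbon).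

Step 7
Reactants: 14 linear trienone
Product: 16 tricyclic δ-lactone (2R,3S,4S): ring D cis-fused on C3–C4; C4–CH3 α; C2–OSiMe2t-Bu β; C5=C1; C10(CH3)=C9; C8(OCH3)=C7; C6H2, via hydroxy ester 15 (not isolated)
Conditions: CeCl3 (anhydrous), MeLi, THF, −78 °C; add 14; −78 → 23 °C
Reagents that add atoms: methyllithium (transferred as MeCeCl2), [Li]C
Why: 1,2-selective organocerium addition to the trienone carbonyl from the α face, anti to the cis C2 silyl ether and C3 chain, sets C4 (CH3 α, O β), and the tertiary alkoxide then closes ring D by acyl substitution on the methyl ester (6-exo-trig lactonisation), which only the cis arrangement allows.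

Step 8
Reactants: 17 6-bromo-2-benzofuran-1(3H)-one (6-bromophthalide); 18 (3-bromopropoxy)(tert-butyl)dimethylsilane
Product: 20 6-bromo-1-[3-(tert-butyldimethylsilyloxy)propyl]-1,3-dihydro-2-benzofuran-1-ol, via Grignard reagent 19 (not isolated)
Conditions: 18, Mg, THF, 40 °C; add to 17, THF, −78 °C; H2O
Reagents that add atoms: none
Why: Single Grignard addition to the lactone carbonyl at low temperature stops at the magnesium hemiketal (lactol after work-up), the aryl bromide being inert to alkylmagnesium exchange at −78 °C.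

Step 9
Reactants: 20 lactol
Product: 21 {4-bromo-2-[5-(tert-butyldimethylsilyloxy)pent-1-en-2-yl]phenyl}methanol
Conditions: Ph3PCH3Br (3 equiv), KOt-Bu (3 equiv), THF, 0 → 60 °C
Reagents that add atoms: methyltriphenylphosphonium bromide, C[P+](c1ccccc1)(c1ccccc1)c1ccccc1.[Br-]
Why: Wittig methylenation of the ring-opened keto alkoxide form of the lactol converts the aryl ketone into the 1,1-disubstituted alkene and frees the benzylic alcohol.

Step 10
Reactants: 21 alkenyl benzyl alcohol
Product: 22 4-bromo-2-[5-(tert-butyldimethylsilyloxy)pent-1-en-2-yl]-1-[(4-methoxybenzyloxy)methyl]benzene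
Conditions: NaH, 4-methoxybenzyl chloride, Bu4NI (cat.), THF/DMF, 0 → 23 °C
Reagents that add atoms: 4-methoxybenzyl chloride, COc1ccc(CCl)cc1
Why: Williamson etherification of the primary benzylic alkoxide gives a 4-methoxybenzyl ether that is orthogonal to the silyl ethers and removable oxidatively at the end.

Step 11
Reactants: 22 alkene
Product: 23 4-bromo-1-[(4-methoxybenzyloxy)methyl]-2-[(2R)-5-(tert-butyldimethylsilyloxy)pentan-2-yl]benzene
Conditions: H2 (2 bar), [Ir(cod)(t-Bu-PHOX)][B(3,5-(CF3)2C6H3)4] (1 mol%, enantiomer giving (R)-23), CH2Cl2, 23 °C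
Reagents that add atoms: none
Why: Iridium-catalysed asymmetric hydrogenation of a 1,1-disubstituted aryl alkene with a chiral P,N ligand should set the benzylic (R) centre under catalyst control while leaving the aryl bromide and both ethers intact.

Step 12
Reactants: 16 tricyclic δ-lactone; 23 aryl bromide
Product: 24 α-aryl lactone (2R,3S,4S,11′R): lactone 16 carrying at C11′ the 4-[(4-methoxybenzyloxy)methyl]-3-[(2R)-5-(tert-butyldimethylsilyloxy)pentan-2-yl]phenyl group
Conditions: LiN(SiMe3)2, THF, −78 °C; ZnCl2, −78 → 0 °C; 23, Pd(dba)2 (5 mol%), P(t-Bu)3 (10 mol%), 23 → 45 °C; then DBU (0.3 equiv), CH2Cl2, 23 °C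
Reagents that add atoms: none
Why: Palladium-catalysed α-arylation of a zinc ester enolate works here because the ring D lactone is the only carbonyl and C11′ its only enolisable position, and the DBU stage should equilibrate C11′ to the epimer with a pseudo-equatorial aryl group on the conformer that keeps C4–CH3 equatorial, expected to be (11′R).

Step 13
Reactants: 25 diallyl malonate
Product: 26 diallyl 2-bromomalonate
Conditions: N-bromosuccinimide, Mg(ClO4)2 (cat.), MeCN, 23 °C
Reagents that add atoms: N-bromosuccinimide, O=C1CCC(=O)N1Br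
Why: Electrophilic α-bromination of the malonate enol by N-bromosuccinimide under mild Lewis acid catalysis provides the radical precursor for step 14.

Step 14
Reactants: 24 α-aryl lactone; 26 diallyl 2-bromomalonate
Product: 27 malonyl dienone: C8 ketone; C9=C10(CH3); C1=C5; C6H2; C7 bearing CH(CO2CH2CH=CH2)2 (C7 epimers); otherwise as 24
Conditions: Ir(ppy)3 (1 mol%), 2,6-lutidine, MeCN/H2O (10:1), blue LEDs, 23 °C
Reagents that add atoms: water, O
Why: Photoredox radical alkylation of an enol ether, in which the electrophilic malonyl radical should add to C7 (β-carbon of the arene-derived methyl enol ether and terminus of the conjugated tetraene), the α-methoxy pentadienyl radical is oxidised to the oxocarbenium ion, and hydrolysis gives the C8 ketone directly as the most substituted linear dienone; C7 forms as an epimer mixture that step 15 corrects.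

Step 15
Reactants: 27 malonyl dienone
Product: 28 ketone (7R,10S): C10–H α and C14 β; C7 malonyl β; C9H2; C1=C5 kept
Conditions: Cu(OAc)2 (5 mol%), 1,2-bis(diphenylphosphino)benzene (5 mol%), PhSiH3, t-BuOH, toluene, 0 → 23 °C; then DBU (3 equiv), toluene, 50 °C
Reagents that add atoms: none
Why: Copper hydride 1,4-reduction of a β,β-disubstituted enone should deliver hydride to C10 from the α face, opposite the C2 silyl ether and ring D that cover the β face (C14 ends β), with the fully substituted δ-carbon C5 disfavouring 1,6-reduction, and the DBU stage then equilibrates C7 (α to the ketone) to the pseudo-equatorial β-malonyl epimer and re-equilibrates C11′.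

Step 16
Reactants: 28 ketone
Product: 30 8β-mesylate (8R): C8–OSO2CH3 cis to the C7 malonyl group, via cis-alcohol 29 (not isolated)
Conditions: LiBH(s-Bu)3 (1.3 equiv), THF, −78 °C; AcOH, −78 °C; then MeSO2Cl, Et3N, CH2Cl2, −20 → 0 °C
Reagents that add atoms: methanesulfonyl chloride, CS(=O)(=O)Cl
Why: Hindered borohydride reduction should attack the C8 ketone from the α face, anti to the C7 malonyl group and the pseudo-axial C14, giving the 8β (cis) alcohol, which is quenched cold before it can lactonise and sulfonylated with retention.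

Step 17
Reactants: 30 8β-mesylate
Product: 33 α-methylene lactone (target skeleton with C2–OSiMe2t-Bu, side-chain OSiMe2t-Bu and benzylic 4-methoxybenzyl ether), via diacid mesylate 31 (not isolated), via carboxy lactone 32 (not isolated)
Conditions: Pd(PPh3)4 (5 mol%), morpholine (6 equiv), THF, 23 → 45 °C; then 37% aq. CH2O, AcOH (excess), NaOAc, 60 °C
Reagents that add atoms: formaldehyde, C=O
Why: Zerovalent-palladium allyl ester cleavage (allyl transfer to morpholine) frees the malonate carboxylates, one of which displaces the C8 mesylate in a 5-exo-tet SN2 lactonisation with inversion (C8–O α, trans-fused ring A), and the remaining α-carboxy lactone undergoes decarboxylative Mannich methylenation, conditions that leave the more acidic C11′–H untouched.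

Step 18
Reactants: 33 α-methylene lactone
Product: 34 diol (C2–OH and side-chain CH2OH free; benzylic 4-methoxybenzyl ether kept)
Conditions: HF·pyridine, pyridine, THF, 0 → 23 °C
Reagents that add atoms: none
Why: Fluoride-mediated desilylation under buffered conditions removes both silyl ethers and leaves the 4-methoxybenzyl ether, both lactones and the exocyclic methylene untouched.

Step 19
Reactants: 34 diol
Product: 35 diacetate (C2–OAc and side-chain OAc; benzylic 4-methoxybenzyl ether kept)
Conditions: Ac2O, pyridine, DMAP (cat.), CH2Cl2, 0 → 23 °C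
Reagents that add atoms: acetic anhydride, CC(=O)OC(C)=O
Why: Nucleophile-catalysed acetylation of the secondary allylic C2 alcohol and the primary side-chain alcohol installs both acetates of the target with retention at C2.

Step 20
Reactants: 35 diacetate
Product: 36 CNP0205574.1
Conditions: DDQ, CH2Cl2/pH 7 buffer, 0 °C
Reagents that add atoms: none
Why: Oxidative cleavage of the 4-methoxybenzyl ether by hydride abstraction with DDQ and hydrolysis of the resulting oxocarbenium ion frees the benzylic alcohol without affecting the acetates, the lactones or any stereocentre.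

Compound list
1 | (4R)-4-benzyl-1,3-oxazolidin-2-one | O=C1N[C@H](Cc2ccccc2)CO1 | starting material
2 | methyl 5-chloro-5-oxopentanoate | COC(=O)CCCC(Cl)=O | starting material
3 | methyl 5-[(4R)-4-benzyl-2-oxo-1,3-oxazolidin-3-yl]-5-oxopentanoate | COC(=O)CCCC(=O)N1[C@H](Cc2ccccc2)COC1=O | intermediate
4 | 4-methoxy-2-methylbenzaldehyde | COc1ccc(C=O)c(C)c1 | starting material
5 | trimethylsilyl ether of aldol adduct 6 | COC(=O)CC[C@H](C(=O)N1[C@H](Cc2ccccc2)COC1=O)[C@@H](O[Si](C)(C)C)c1ccc(OC)cc1C | intermediate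
6 | methyl (4S)-5-[(4R)-4-benzyl-2-oxo-1,3-oxazolidin-3-yl]-4-[(R)-hydroxy(4-methoxy-2-methylphenyl)methyl]-5-oxopentanoate | COC(=O)CC[C@H](C(=O)N1[C@H](Cc2ccccc2)COC1=O)[C@@H](O)c1ccc(OC)cc1C | intermediate
7 | methyl (4S)-5-[(4R)-4-benzyl-2-oxo-1,3-oxazolidin-3-yl]-4-[(R)-(tert-butyldimethylsilyloxy)(4-methoxy-2-methylphenyl)methyl]-5-oxopentanoate | COC(=O)CC[C@H](C(=O)N1[C@H](Cc2ccccc2)COC1=O)[C@@H](O[Si](C)(C)C(C)(C)C)c1ccc(OC)cc1C | intermediate
8 | (2S)-2-[(R)-(tert-butyldimethylsilyloxy)(4-methoxy-2-methylphenyl)methyl]-5-methoxy-5-oxopentanoic acid | COC(=O)CC[C@H](C(=O)O)[C@@H](O[Si](C)(C)C(C)(C)C)c1ccc(OC)cc1C | intermediate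
9 | isobutyl carbonic mixed anhydride of acid 8 | COC(=O)CC[C@H](C(=O)OC(=O)OCC(C)C)[C@@H](O[Si](C)(C)C(C)(C)C)c1ccc(OC)cc1C | intermediate
10 | methyl (4S)-4-[(R)-(tert-butyldimethylsilyloxy)(4-methoxy-2-methylphenyl)methyl]-6-diazo-5-oxohexanoate | COC(=O)CC[C@H](C(=O)C=[N+]=[N-])[C@@H](O[Si](C)(C)C(C)(C)C)c1ccc(OC)cc1C | intermediate
11 | norcaradiene (cyclopropane C5–C1–C6; C7=C8(OCH3); C9=C10(CH3); C4 ketone; 2R,3S; new centres as mixture) | COC(=O)CC[C@@H]1C(=O)C2C3C=C(OC)C=C(C)C23[C@@H]1O[Si](C)(C)C(C)(C)C | intermediate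
12 | methyl 3-[(2S,3R)-3-(tert-butyldimethylsilyloxy)-6-methoxy-4-methyl-1-oxo-1,2,3,8a-tetrahydroazulen-2-yl]propanoate (C5–H epimers) | COC(=O)CC[C@@H]1C(=O)C2C=CC(OC)=CC(C)=C2[C@@H]1O[Si](C)(C)C(C)(C)C | intermediate
13 | methyl 3-[(2S,3R)-3-(tert-butyldimethylsilyloxy)-6-methoxy-4-methyl-1-oxo-1,2,3,4-tetrahydroazulen-2-yl]propanoate (C10 epimers) | COC(=O)CC[C@@H]1C(=O)C2=C([C@@H]1O[Si](C)(C)C(C)(C)C)C(C)C=C(OC)C=C2 | intermediate
14 | methyl 3-[(2S,3R)-3-(tert-butyldimethylsilyloxy)-6-methoxy-4-methyl-1-oxo-1,2,3,8-tetrahydroazulen-2-yl]propanoate | COC(=O)CC[C@@H]1C(=O)C2=C([C@@H]1O[Si](C)(C)C(C)(C)C)C(C)=CC(OC)=CC2 | intermediate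
15 | methyl 3-[(1S,2S,3R)-3-(tert-butyldimethylsilyloxy)-1-hydroxy-6-methoxy-1,4-dimethyl-1,2,3,8-tetrahydroazulen-2-yl]propanoate | COC(=O)CC[C@@H]1[C@](C)(O)C2=C([C@@H]1O[Si](C)(C)C(C)(C)C)C(C)=CC(OC)=CC2 | intermediate
16 | tricyclic δ-lactone (2R,3S,4S): ring D cis-fused on C3–C4; C4–CH3 α; C2–OSiMe2t-Bu β; C5=C1; C10(CH3)=C9; C8(OCH3)=C7; C6H2 | CC1=CC(OC)=CCC2=C1[C@H](O[Si](C)(C)C(C)(C)C)[C@@H]1CCC(=O)O[C@]21C | intermediate
17 | 6-bromo-2-benzofuran-1(3H)-one | O=C1OCc2ccc(Br)cc21 | starting material
18 | (3-bromopropoxy)(tert-butyl)dimethylsilane | CC(C)(C)[Si](C)(C)OCCCBr | starting material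
19 | [3-(tert-butyldimethylsilyloxy)propyl]magnesium bromide | CC(C)(C)[Si](C)(C)OCCC[Mg]Br | intermediate
20 | 6-bromo-1-[3-(tert-butyldimethylsilyloxy)propyl]-1,3-dihydro-2-benzofuran-1-ol (racemic hemiketal) | OC1(CCCO[Si](C)(C)C(C)(C)C)OCc2ccc(Br)cc21 | intermediate
21 | {4-bromo-2-[5-(tert-butyldimethylsilyloxy)pent-1-en-2-yl]phenyl}methanol | C=C(CCCO[Si](C)(C)C(C)(C)C)c1cc(Br)ccc1CO | intermediate
22 | 4-bromo-2-[5-(tert-butyldimethylsilyloxy)pent-1-en-2-yl]-1-[(4-methoxybenzyloxy)methyl]benzene | C=C(CCCO[Si](C)(C)C(C)(C)C)c1cc(Br)ccc1COCc1ccc(OC)cc1 | intermediate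
23 | 4-bromo-1-[(4-methoxybenzyloxy)methyl]-2-[(2R)-5-(tert-butyldimethylsilyloxy)pentan-2-yl]benzene | C[C@H](CCCO[Si](C)(C)C(C)(C)C)c1cc(Br)ccc1COCc1ccc(OC)cc1 | intermediate
24 | α-aryl lactone (2R,3S,4S,11′R): 16 with the aryl group of 23 at C11′ | CC1=CC(OC)=CCC2=C1[C@H](O[Si](C)(C)C(C)(C)C)[C@@H]1C[C@H](c3ccc(COCc4ccc(OC)cc4)c([C@H](C)CCCO[Si](C)(C)C(C)(C)C)c3)C(=O)O[C@]21C | intermediate
25 | diallyl malonate | C=CCOC(=O)CC(=O)OCC=C | starting material
26 | diallyl 2-bromomalonate | C=CCOC(=O)C(Br)C(=O)OCC=C | intermediate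
27 | malonyl dienone: C8 ketone; C9=C10; C1=C5; C7–CH(CO2allyl)2 (C7 epimers) | CC1=CC(=O)C(C(C(=O)OCC=C)C(=O)OCC=C)CC2=C1[C@H](O[Si](C)(C)C(C)(C)C)[C@@H]1C[C@H](c3ccc(COCc4ccc(OC)cc4)c([C@H](C)CCCO[Si](C)(C)C(C)(C)C)c3)C(=O)O[C@]21C | intermediate
28 | ketone (7R,10S): C14 β; C7 malonyl β; C1=C5 | C[C@H]1CC(=O)[C@@H](C(C(=O)OCC=C)C(=O)OCC=C)CC2=C1[C@H](O[Si](C)(C)C(C)(C)C)[C@@H]1C[C@H](c3ccc(COCc4ccc(OC)cc4)c([C@H](C)CCCO[Si](C)(C)C(C)(C)C)c3)C(=O)O[C@]21C | intermediate
29 | 8β-alcohol (8R), cis to the C7 malonyl group | C[C@H]1C[C@@H](O)[C@@H](C(C(=O)OCC=C)C(=O)OCC=C)CC2=C1[C@H](O[Si](C)(C)C(C)(C)C)[C@@H]1C[C@H](c3ccc(COCc4ccc(OC)cc4)c([C@H](C)CCCO[Si](C)(C)C(C)(C)C)c3)C(=O)O[C@]21C | intermediate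
30 | 8β-mesylate (8R) | C[C@H]1C[C@@H](OS(C)(=O)=O)[C@@H](C(C(=O)OCC=C)C(=O)OCC=C)CC2=C1[C@H](O[Si](C)(C)C(C)(C)C)[C@@H]1C[C@H](c3ccc(COCc4ccc(OC)cc4)c([C@H](C)CCCO[Si](C)(C)C(C)(C)C)c3)C(=O)O[C@]21C | intermediate
31 | malonic acid 8β-mesylate | C[C@H]1C[C@@H](OS(C)(=O)=O)[C@@H](C(C(=O)O)C(=O)O)CC2=C1[C@H](O[Si](C)(C)C(C)(C)C)[C@@H]1C[C@H](c3ccc(COCc4ccc(OC)cc4)c([C@H](C)CCCO[Si](C)(C)C(C)(C)C)c3)C(=O)O[C@]21C | intermediate
32 | trans-fused α-carboxy-γ-lactone (7R,8S; C11 epimers) | OC(=O)C1C(=O)O[C@H]2C[C@H](C)C3=C(C[C@H]12)[C@@]1(C)OC(=O)[C@@H](c2ccc(COCc4ccc(OC)cc4)c([C@H](C)CCCO[Si](C)(C)C(C)(C)C)c2)C[C@H]1[C@H]3O[Si](C)(C)C(C)(C)C | intermediate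
33 | α-methylene lactone: target skeleton with C2–OSiMe2t-Bu, side-chain OSiMe2t-Bu and benzylic 4-methoxybenzyl ether | C=C1C(=O)O[C@H]2C[C@H](C)C3=C(C[C@H]12)[C@@]1(C)OC(=O)[C@@H](c2ccc(COCc4ccc(OC)cc4)c([C@H](C)CCCO[Si](C)(C)C(C)(C)C)c2)C[C@H]1[C@H]3O[Si](C)(C)C(C)(C)C | intermediate
34 | diol: C2–OH and side-chain CH2OH free; benzylic 4-methoxybenzyl ether | C=C1C(=O)O[C@H]2C[C@H](C)C3=C(C[C@H]12)[C@@]1(C)OC(=O)[C@@H](c2ccc(COCc4ccc(OC)cc4)c([C@H](C)CCCO)c2)C[C@H]1[C@H]3O | intermediate
35 | diacetate with benzylic 4-methoxybenzyl ether | C=C1C(=O)O[C@H]2C[C@H](C)C3=C(C[C@H]12)[C@@]1(C)OC(=O)[C@@H](c2ccc(COCc4ccc(OC)cc4)c([C@H](C)CCCOC(C)=O)c2)C[C@H]1[C@H]3OC(C)=O | intermediate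
36 | CNP0205574.1 | C=C1C(=O)O[C@H]2C[C@H](C)C3=C(C[C@H]12)[C@@]1(C)OC(=O)[C@@H](c2ccc(CO)c([C@H](C)CCCOC(C)=O)c2)C[C@H]1[C@H]3OC(C)=O | target

Total step count: 20. Longest linear sequence: 15 (steps 1–7, 12, 14–20).

Steps most likely to fail

Step 6. The double-bond migration after ring expansion may not converge on 14: a push–pull isomer (C5=C6, C7=C8) could compete, C3 could epimerise on long exposure to base or heat, or the carbenoid could divert into insertion pathways. The fallback sets out from 10 and separates ring formation from the isomer funnel. The reaction is stopped after the Et3N stage at the cross-conjugated trienone 13, which is isolated as its C10 epimer mixture. MeCeCl2 addition then gives hydroxy ester F1, which lactonises to the cross-conjugated lactone F2. F2 has no carbonyl conjugated to the triene, so only the endocyclic-alkene isomers are accessible, and heating (toluene, 120 °C) moves the C10 hydrogen to C6 by a purely sigmatropic [1,5]-shift. The route is rejoined at 16.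

Step 14. The malonyl radical may add at another position of the tetraene, or the electron-rich polyene may be oxidised by the photocatalyst cycle before the C–C bond forms. The fallback sets out from 24 and makes the ketone first. Mild hydrolysis (oxalic acid, wet THF) gives dienone F3. Soft enolisation (Me3SiOTf, Et3N) gives the cross-conjugated silyl dienol ether F4. F4 is alkylated with 26 in an Et3B/air-initiated bromine-transfer chain without photocatalyst or oxidant. The route is rejoined at 27.

Step 17. The C8 mesylate may undergo elimination, or the free alcohol may close to the cis lactone, before the carboxylate displaces with inversion. The fallback sets out from 28 and exchanges the order of events. The allyl esters are removed first (Pd(PPh3)4, morpholine) to give keto malonic acid F5. Reduction of its dicarboxylate with LiBH(s-Bu)3 gives the 8β-hydroxy malonic acid F6, which cannot lactonise under basic conditions. Mitsunobu lactonisation (PPh3, diisopropyl azodicarboxylate) activates the alcohol and closes ring A with inversion. The route is rejoined at 32, which is methylenated as in step 17.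

Further compounds
F1 | step 6 | methyl 3-[(1S,2S,3R)-3-(tert-butyldimethylsilyloxy)-1-hydroxy-6-methoxy-1,4-dimethyl-1,2,3,4-tetrahydroazulen-2-yl]propanoate (C10 epimers) | COC(=O)CC[C@@H]1[C@](C)(O)C2=C([C@@H]1O[Si](C)(C)C(C)(C)C)C(C)C=C(OC)C=C2
F2 | step 6 | cross-conjugated lactone (2R,3S,4S): as 16 but C6=C7, C8(OCH3)=C9 and C10–H (C10 epimers) | CC1C=C(OC)C=CC2=C1[C@H](O[Si](C)(C)C(C)(C)C)[C@@H]1CCC(=O)O[C@]21C
F3 | step 14 | dienone: as 27 without the malonyl group (C7H2) | CC1=CC(=O)CCC2=C1[C@H](O[Si](C)(C)C(C)(C)C)[C@@H]1C[C@H](c3ccc(COCc4ccc(OC)cc4)c([C@H](C)CCCO[Si](C)(C)C(C)(C)C)c3)C(=O)O[C@]21C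
F4 | step 14 | 8-trimethylsilyloxy triene (C7=C8, C9=C10, C1=C5) | CC1=CC(O[Si](C)(C)C)=CCC2=C1[C@H](O[Si](C)(C)C(C)(C)C)[C@@H]1C[C@H](c3ccc(COCc4ccc(OC)cc4)c([C@H](C)CCCO[Si](C)(C)C(C)(C)C)c3)C(=O)O[C@]21C
F5 | step 17 | keto malonic acid (7R,10S) | C[C@H]1CC(=O)[C@@H](C(C(=O)O)C(=O)O)CC2=C1[C@H](O[Si](C)(C)C(C)(C)C)[C@@H]1C[C@H](c3ccc(COCc4ccc(OC)cc4)c([C@H](C)CCCO[Si](C)(C)C(C)(C)C)c3)C(=O)O[C@]21C
F6 | step 17 | 8β-hydroxy malonic acid (7R,8R,10S) | C[C@H]1C[C@@H](O)[C@@H](C(C(=O)O)C(=O)O)CC2=C1[C@H](O[Si](C)(C)C(C)(C)C)[C@@H]1C[C@H](c3ccc(COCc4ccc(OC)cc4)c([C@H](C)CCCO[Si](C)(C)C(C)(C)C)c3)C(=O)O[C@]21C
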